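**Retrosynthetic overview**
1. Target 21 ⇐ triol 17 (acylation of the equatorial 9-OH through a stannylene acetal) ⇐ bis-epoxide 14 by two trans-diaxial openings (isopropenyl at C7, hydride at C3).
2. 14 ⇐ bicyclic dienol 13 (Δ2, Δ7, 9α-OH) by α-face epoxidation of both ring alkenes.
3. 13 ⇐ open-chain (Z)-enal 12 by one cation–olefin cascade (step 8): ring B closes first (C9–C10, aldehyde onto the trisubstituted alkene), ring A second (C5–C4, allylsilane capture).
4. 12 ⇐ allylic bromide 8 + propargyl alcohol 9 (copper coupling, semi-hydrogenation, oxidation); 8 ⇐ β-silyl ester 3 (reduction/Wittig, reduction, bromination).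
5. 3 ⇐ ethyl sorbate 1 + silylborane 2 (enantioselective conjugate silylation); this single stereocentre later fixes the absolute configuration of the decalin.

Assumption: bicyclic compounds are described with eremophilane numbering (ring A = C1–C4, C5, C10; ring B = C5–C10; methyls on C4 and C5; β = face of the C5 methyl), so the target is 2α,8α-dihydroxy-9α-acyloxy-4β,5β-dimethyl-7β-isopropenyl-10αH; the ligand antipode in step 1 is taken to be the one that gives (R)-3, to be confirmed on the first run.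

**Route**

Step 1
Reactants: 1 ethyl (2E,4E)-hexa-2,4-dienoate; 2 dimethyl(phenyl)(4,4,5,5-tetramethyl-1,3,2-dioxaborolan-2-yl)silane
Product: 3 ethyl (3R,4E)-3-[dimethyl(phenyl)silyl]hex-4-enoate
Conditions: Cu(acac)2 (5 mol %), (S,S)-6,6′-bis(1-hydroxy-2,2-dimethylpropyl)-2,2′-bipyridine (6 mol %), H2O, rt, 24 h
Reagents that add atoms: silylborane (2), CC1(C)OB(OC1(C)C)[Si](C)(C)c1ccccc1
Why: Copper-catalysed enantioselective conjugate silylation (silyl transfer from the Si–B reagent to the β-carbon, expected to be 1,4 rather than 1,6 for an open-chain dienoate), in which the chiral bipyridine selects the β-face so that the silyl-bearing centre is R and the 4E-alkene is untouched, giving an (E)-crotylsilane.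

Step 2
Reactants: 3 ethyl (3R,4E)-3-[dimethyl(phenyl)silyl]hex-4-enoate; 4 ethyl 2-(triphenyl-λ5-phosphanylidene)propanoate
Product: 6 ethyl (2E,5R,6E)-5-[dimethyl(phenyl)silyl]-2-methylocta-2,6-dienoate, via β-silyl aldehyde 5 (not isolated)
Conditions: i-Bu2AlH (1.05 equiv), CH2Cl2, −78 °C, 1 h; then 4 (1.5 equiv), −78 °C → rt, 12 h
Reagents that add atoms: ethyl 2-(triphenyl-λ5-phosphanylidene)propanoate (4), CCOC(=O)C(C)=P(c1ccccc1)(c1ccccc1)c1ccccc1
Why: Partial ester reduction followed in the same flask by Wittig olefination with a stabilised α-methyl ylide gives the (E)-trisubstituted enoate; the silyl stereocentre is β to the carbonyl and cannot epimerise.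

Step 3
Reactants: 6 ethyl (2E,5R,6E)-5-[dimethyl(phenyl)silyl]-2-methylocta-2,6-dienoate
Product: 7 (2E,5R,6E)-5-[dimethyl(phenyl)silyl]-2-methylocta-2,6-dien-1-ol
Conditions: i-Bu2AlH (2.2 equiv), CH2Cl2, −78 → 0 °C; aq. potassium sodium tartrate
Reagents that add atoms: none
Why: 1,2-Reduction of the enoate to the allylic alcohol by the aluminium hydride, which leaves the allylsilane and both alkenes untouched.

Step 4
Reactants: 7 (2E,5R,6E)-5-[dimethyl(phenyl)silyl]-2-methylocta-2,6-dien-1-ol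
Product: 8 (2E,5R,6E)-1-bromo-5-[dimethyl(phenyl)silyl]-2-methylocta-2,6-diene
Conditions: CBr4, PPh3, 2,6-lutidine, CH2Cl2, 0 °C, 30 min
Reagents that add atoms: tetrabromomethane, BrC(Br)(Br)Br
Why: Appel bromination under buffered neutral conditions gives the primary allylic bromide without allylic transposition or protodesilylation.

Step 5
Reactants: 8 (2E,5R,6E)-1-bromo-5-[dimethyl(phenyl)silyl]-2-methylocta-2,6-diene; 9 prop-2-yn-1-ol
Product: 10 (5E,8R,9E)-8-[dimethyl(phenyl)silyl]-5-methylundeca-5,9-dien-2-yn-1-ol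
Conditions: 9 (1.5 equiv), CuI (20 mol %), NaI (20 mol %), K2CO3 (1.5 equiv), DMF, rt, 16 h
Reagents that add atoms: prop-2-yn-1-ol (9), C#CCO
Why: Copper-acetylide allylic substitution (SN2 at the primary allylic carbon) gives the skipped enyne with the (E)-trisubstituted alkene retained and the free hydroxyl tolerated.

Step 6
Reactants: 10 (5E,8R,9E)-8-[dimethyl(phenyl)silyl]-5-methylundeca-5,9-dien-2-yn-1-ol
Product: 11 (2Z,5E,8R,9E)-8-[dimethyl(phenyl)silyl]-5-methylundeca-2,5,9-trien-1-ol
Conditions: H2 (1 atm), Pd/CaCO3 poisoned with Pb(OAc)2 (5 wt % Pd), quinoline, EtOAc, rt, stopped at 1 equiv H2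
Reagents that add atoms: none
Why: Lindlar semi-hydrogenation adds H2 syn to the alkyne only, giving the (Z)-allylic alcohol while the di- and trisubstituted alkenes are not reduced.

Step 7
Reactants: 11 (2Z,5E,8R,9E)-8-[dimethyl(phenyl)silyl]-5-methylundeca-2,5,9-trien-1-ol
Product: 12 (2Z,5E,8R,9E)-8-[dimethyl(phenyl)silyl]-5-methylundeca-2,5,9-trienal
Conditions: PhI(OAc)2 (1.2 equiv), TEMPO (10 mol %), CH2Cl2, 0 °C → rt; crude used at once
Reagents that add atoms: none
Why: Oxoammonium-mediated (TEMPO) oxidation stops at the aldehyde and is a standard way to make (Z)-enals without Z→E isomerisation; no strong acid or base is present to conjugate the skipped diene.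

Step 8
Reactants: 12 (2Z,5E,8R,9E)-8-[dimethyl(phenyl)silyl]-5-methylundeca-2,5,9-trienal
Product: 13 (1R,4aR,5S,8aR)-4a,5-dimethyl-1,4,4a,5,8,8a-hexahydronaphthalen-1-ol
Conditions: MeAlCl2 (1.2 equiv), CH2Cl2 (0.005 M), −78 °C, 1 h; aq. potassium sodium tartrate
Reagents that add atoms: none
Why: Proposed new method: a (Z)-enal-initiated, allylsilane-terminated cation–olefin bicyclisation in which the aluminium-complexed aldehyde carbon C9 is attacked by C10 of the (E)-trisubstituted alkene through a half-chair (ring B, as in the acid-mediated closure of neral to isopiperitenol) and the resulting tertiary C5 cation is captured in a chair by C4 of the (E)-crotylsilane with anti-SE2′ loss of silicon (ring A, Δ2), the closest known reaction types being aldehyde- or acetal-initiated, allylsilane-terminated polyene cyclisations and chirality transfer from (E)-crotylsilanes; the (E)-C5=C10 geometry gives the trans ring fusion, the (E)-crotyl unit places the C4 methyl equatorial and cis to the C5 methyl, the O–Al group sits pseudo-equatorial (9α) away from the axial C5 methyl, and only the chair–chair array that holds the (R)-C–Si bond axial and anti to the forming C4–C5 bond is productive, which fixes the absolute configuration.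

Step 9
Reactants: 13 (1R,4aR,5S,8aR)-4a,5-dimethyl-1,4,4a,5,8,8a-hexahydronaphthalen-1-ol
Product: 14 2α,3α:7α,8α-diepoxy-4β,5β-dimethyl-10αH-trans-decalin-9α-ol
Conditions: mCPBA (2.3 equiv), CH2Cl2, 0 °C, 4 h; basic aqueous work-up
Reagents that add atoms: mCPBA, OOC(=O)c1cccc(Cl)c1
Why: Prilezhaev epoxidation of both ring alkenes, Δ7 syn to the pseudo-equatorial allylic 9α-hydroxyl (Henbest hydrogen-bond delivery, the case where peracids outperform vanadium catalysts) and Δ2 from the α-face away from the axial C5 methyl as for 5α-steroid 2-enes, giving the α,α-bis-epoxide.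

Step 10
Reactants: 14 2α,3α:7α,8α-diepoxy-4β,5β-dimethyl-10αH-trans-decalin-9α-ol; 15 isopropenylmagnesium bromide
Product: 16 2α,3α-epoxy-4β,5β-dimethyl-7β-(prop-1-en-2-yl)-10αH-trans-decalin-8α,9α-diol
Conditions: 15 (6 equiv), CuI (30 mol %), THF, −30 → 0 °C; aq. NH4Cl
Reagents that add atoms: isopropenylmagnesium bromide (15), C=C(C)[Mg]Br
Why: Copper-catalysed Grignard epoxide opening under Fürst–Plattner control, where only β-attack at C7 gives the trans-diaxial product (7β-isopropenyl, 8α-OH; the same trajectory as methyl Grignard opening of steroid 5α,6α-epoxides) and the magnesium 9-alkoxide activates this epoxide, while the ring A epoxide is expected to be spared because its diaxial site C3 is flanked by the C4 methyl and the syn-axial C5 methyl.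

Step 11
Reactants: 16 2α,3α-epoxy-4β,5β-dimethyl-7β-(prop-1-en-2-yl)-10αH-trans-decalin-8α,9α-diol
Product: 17 (1S,2R,3R,4aR,5S,7S,8aR)-4a,5-dimethyl-3-(prop-1-en-2-yl)decahydronaphthalene-1,2,7-triol
Conditions: LiBHEt3 (5 equiv), THF, 0 → 40 °C; H2O quench
Reagents that add atoms: none
Why: Hydride SN2 opening of the remaining epoxide follows the Fürst–Plattner rule (axial hydride to C3 from the β-face) and leaves the axial 2α-alcohol, as in hydride opening of 2α,3α-epoxy-5α-steroids, with the isopropenyl group inert.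

Step 12
Reactants: 17 (1S,2R,3R,4aR,5S,7S,8aR)-4a,5-dimethyl-3-(prop-1-en-2-yl)decahydronaphthalene-1,2,7-triol; 18 (2E)-3-methylpent-2-enoic acid
Product: 21 (1S,2R,3R,4aR,5S,7S,8aR)-2,7-dihydroxy-4a,5-dimethyl-3-(prop-1-en-2-yl)decahydronaphthalen-1-yl (2E)-3-methylpent-2-enoate, via enoyl chloride 19 (not isolated), via stannylene acetal 20 (not isolated)
Conditions: 18, 1-chloro-N,N,2-trimethylprop-1-en-1-amine (1.1 equiv), CH2Cl2, 0 °C → rt (gives 19); separately 17, Bu2SnO (1.05 equiv), toluene, reflux with water removal (gives 20); then 19 added at 0 °C → rt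
Reagents that add atoms: (2E)-3-methylpent-2-enoic acid (18), OC(=O)/C=C(\C)CC
Why: Regioselective stannylene-acetal acylation, in which the cis-8,9-diol forms the five-membered dibutylstannylene and its equatorial oxygen (O9) is acylated by the acid chloride under base-free conditions, so the β,β-disubstituted enoate is not deconjugated and the axial 2- and 8-hydroxyls stay free.

**Compound list**
1 | ethyl (2E,4E)-hexa-2,4-dienoate (ethyl sorbate) | C/C=C/C=C/C(=O)OCC | starting material
2 | dimethyl(phenyl)(4,4,5,5-tetramethyl-1,3,2-dioxaborolan-2-yl)silane | CC1(C)OB(OC1(C)C)[Si](C)(C)c1ccccc1 | starting material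
3 | ethyl (3R,4E)-3-[dimethyl(phenyl)silyl]hex-4-enoate | C/C=C/[C@H]([Si](C)(C)c1ccccc1)CC(=O)OCC | intermediate
4 | ethyl 2-(triphenyl-λ5-phosphanylidene)propanoate | CCOC(=O)C(C)=P(c1ccccc1)(c1ccccc1)c1ccccc1 | starting material
5 | (3R,4E)-3-[dimethyl(phenyl)silyl]hex-4-enal | C/C=C/[C@H]([Si](C)(C)c1ccccc1)CC=O | intermediate
6 | ethyl (2E,5R,6E)-5-[dimethyl(phenyl)silyl]-2-methylocta-2,6-dienoate | C/C=C/[C@H]([Si](C)(C)c1ccccc1)C/C=C(\C)C(=O)OCC | intermediate
7 | (2E,5R,6E)-5-[dimethyl(phenyl)silyl]-2-methylocta-2,6-dien-1-ol | C/C=C/[C@H]([Si](C)(C)c1ccccc1)C/C=C(\C)CO | intermediate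
8 | (2E,5R,6E)-1-bromo-5-[dimethyl(phenyl)silyl]-2-methylocta-2,6-diene | C/C=C/[C@H]([Si](C)(C)c1ccccc1)C/C=C(\C)CBr | intermediate
9 | prop-2-yn-1-ol | C#CCO | starting material
10 | (5E,8R,9E)-8-[dimethyl(phenyl)silyl]-5-methylundeca-5,9-dien-2-yn-1-ol | C/C=C/[C@H]([Si](C)(C)c1ccccc1)C/C=C(\C)CC#CCO | intermediate
11 | (2Z,5E,8R,9E)-8-[dimethyl(phenyl)silyl]-5-methylundeca-2,5,9-trien-1-ol | C/C=C/[C@H]([Si](C)(C)c1ccccc1)C/C=C(\C)C/C=C\CO | intermediate
12 | (2Z,5E,8R,9E)-8-[dimethyl(phenyl)silyl]-5-methylundeca-2,5,9-trienal | C/C=C/[C@H]([Si](C)(C)c1ccccc1)C/C=C(\C)C/C=C\C=O | intermediate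
13 | (1R,4aR,5S,8aR)-4a,5-dimethyl-1,4,4a,5,8,8a-hexahydronaphthalen-1-ol (Δ2,Δ7-dien-9α-ol; trans-fused) | C1C[C@]2(C)[C@@H](C)C=CC[C@H]2[C@H](O)C=1 | intermediate
14 | 2α,3α:7α,8α-diepoxy-4β,5β-dimethyl-10αH-trans-decalin-9α-ol | [C@@H]12C[C@]3(C)[C@@H](C)[C@@H]4O[C@@H]4C[C@H]3[C@H](O)[C@@H]1O2 | intermediate
15 | isopropenylmagnesium bromide | C=C(C)[Mg]Br | starting material
16 | 2α,3α-epoxy-4β,5β-dimethyl-7β-(prop-1-en-2-yl)-10αH-trans-decalin-8α,9α-diol | C=C(C)[C@H]1C[C@]2(C)[C@@H](C)[C@@H]3O[C@@H]3C[C@H]2[C@H](O)[C@@H]1O | intermediate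
17 | (1S,2R,3R,4aR,5S,7S,8aR)-4a,5-dimethyl-3-(prop-1-en-2-yl)decahydronaphthalene-1,2,7-triol | C=C(C)[C@H]1C[C@]2(C)[C@@H](C)C[C@H](O)C[C@H]2[C@H](O)[C@@H]1O | intermediate
18 | (2E)-3-methylpent-2-enoic acid | OC(=O)/C=C(\C)CC | starting material
19 | (2E)-3-methylpent-2-enoyl chloride | ClC(=O)/C=C(\C)CC | intermediate
20 | 8α,9α-O-dibutylstannylene acetal of 17 (2,2-dibutyl-1,3,2-dioxastannolane across C8–C9; 2α-OH free) | C=C(C)[C@H]1C[C@]2(C)[C@@H](C)C[C@H](O)C[C@H]2[C@@H]3O[Sn](CCCC)(CCCC)O[C@H]13 | intermediate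
21 | (1S,2R,3R,4aR,5S,7S,8aR)-2,7-dihydroxy-4a,5-dimethyl-3-(prop-1-en-2-yl)decahydronaphthalen-1-yl (2E)-3-methylpent-2-enoate | C=C(C)[C@H]1C[C@]2(C)[C@@H](C)C[C@H](O)C[C@H]2[C@H](OC(=O)/C=C(\C)CC)[C@@H]1O | target

**Step count and risks**
Total steps: 12. Longest linear sequence: 12 (steps 1–12; 2, 4, 9, 15 and 18 are bought).

The three steps most likely to fail:

Step 8 (key bicyclisation). The skipped (Z)-enal may isomerise or conjugate before it cyclises, the cascade may stop after ring B, or the first closure may not be steered by the remote silane (low dr and ee). The fallback sets out from 12 and comes back to the route at 13. Compound 12 is acetalised with (2R,4R)-pentane-2,4-diol (pyridinium tosylate cat., MgSO4, CH2Cl2, 0 °C) to (4R,6R)-2-[(1Z,4E,7R,8E)-7-[dimethyl(phenyl)silyl]-4-methyldeca-1,4,8-trien-1-yl]-4,6-dimethyl-1,3-dioxane F1. TiCl4 in CH2Cl2 at −78 °C then triggers an acetal-initiated bicyclisation through the more electrophilic oxocarbenium ion. The auxiliary itself sets C9, because the C–O bond next to the axial ring methyl breaks with inversion; by the standard model this is the sense that matches the (R)-silane. The product is the hydroxy ether (2R,4R)-4-{[(1R,4aR,5S,8aR)-4a,5-dimethyl-1,4,4a,5,8,8a-hexahydronaphthalen-1-yl]oxy}pentan-2-ol F2. Dess–Martin oxidation gives (4R)-4-{[(1R,4aR,5S,8aR)-4a,5-dimethyl-1,4,4a,5,8,8a-hexahydronaphthalen-1-yl]oxy}pentan-2-one F3, and K2CO3 in methanol (β-elimination) releases 13.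

Step 10 (isopropenyl opening of the bis-epoxide). The branched nucleophile may be too hindered on the trajectory syn-axial to the C5 methyl, or the ring A epoxide may compete. The fallback sets out from 14 and comes back to the route at 17. Et2AlCl and lithium (trimethylsilyl)acetylide give diethyl[(trimethylsilyl)ethynyl]alane F4 in the flask. After forming the aluminium 9-alkoxide, F4 delivers the slim alkynyl group trans-diaxially to C7 of the hydroxyl-bearing epoxide only (toluene, 0 °C), giving 2α,3α-epoxy-4β,5β-dimethyl-7β-[(trimethylsilyl)ethynyl]-10αH-trans-decalin-8α,9α-diol F5. LiBHEt3 opens the ring A epoxide to 4β,5β-dimethyl-7β-[(trimethylsilyl)ethynyl]-10αH-trans-decalin-2α,8α,9α-triol F6. K2CO3 in methanol removes the silyl group to give 7β-ethynyl-4β,5β-dimethyl-10αH-trans-decalin-2α,8α,9α-triol F7. Zirconium-catalysed methylalumination (Me3Al in excess, Cp2ZrCl2, CH2Cl2; methyl to the internal alkyne carbon) followed by a water quench turns the ethynyl group into the isopropenyl group of 17.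

Step 1 (conjugate silylation). The addition may go 1,6 instead of 1,4, or the ee may be low. This fallback replaces both 1 and 2, so it sets out not from a numbered compound but from commercial (R)-but-3-yn-2-ol (C[C@@H](O)C#C), and it comes back to the route at 3. Hydrosilylation with PhMe2SiH (PtCl2, XPhos, THF, 50 °C) gives (2R,3E)-4-[dimethyl(phenyl)silyl]but-3-en-2-ol F8. Johnson–Claisen rearrangement with triethyl orthoacetate (propanoic acid cat., 140 °C) runs through the ketene acetal {(1E,3R)-3-[(1-ethoxyethenyl)oxy]but-1-en-1-yl}dimethyl(phenyl)silane F9 (not isolated). Its chair transition state with the methyl equatorial transfers the carbinol chirality to the silyl-bearing carbon (R to R) and gives the (E)-alkene of 3.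

**Further compounds**
F1 | step 8 | (4R,6R)-2-[(1Z,4E,7R,8E)-7-[dimethyl(phenyl)silyl]-4-methyldeca-1,4,8-trien-1-yl]-4,6-dimethyl-1,3-dioxane | C/C=C/[C@H]([Si](C)(C)c1ccccc1)C/C=C(\C)C/C=C\C1O[C@H](C)C[C@@H](C)O1
F2 | step 8 | (2R,4R)-4-{[(1R,4aR,5S,8aR)-4a,5-dimethyl-1,4,4a,5,8,8a-hexahydronaphthalen-1-yl]oxy}pentan-2-ol | C1C[C@]2(C)[C@@H](C)C=CC[C@H]2[C@H](O[C@H](C)C[C@@H](C)O)C=1
F3 | step 8 | (4R)-4-{[(1R,4aR,5S,8aR)-4a,5-dimethyl-1,4,4a,5,8,8a-hexahydronaphthalen-1-yl]oxy}pentan-2-one | C1C[C@]2(C)[C@@H](C)C=CC[C@H]2[C@H](O[C@H](C)CC(C)=O)C=1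
F4 | step 10 | diethyl[(trimethylsilyl)ethynyl]alane | CC[Al](CC)C#C[Si](C)(C)C
F5 | step 10 | 2α,3α-epoxy-4β,5β-dimethyl-7β-[(trimethylsilyl)ethynyl]-10αH-trans-decalin-8α,9α-diol | C[Si](C)(C)C#C[C@H]1C[C@]2(C)[C@@H](C)[C@@H]3O[C@@H]3C[C@H]2[C@H](O)[C@@H]1O
F6 | step 10 | 4β,5β-dimethyl-7β-[(trimethylsilyl)ethynyl]-10αH-trans-decalin-2α,8α,9α-triol | C[Si](C)(C)C#C[C@H]1C[C@]2(C)[C@@H](C)C[C@H](O)C[C@H]2[C@H](O)[C@@H]1O
F7 | step 10 | 7β-ethynyl-4β,5β-dimethyl-10αH-trans-decalin-2α,8α,9α-triol | C#C[C@H]1C[C@]2(C)[C@@H](C)C[C@H](O)C[C@H]2[C@H](O)[C@@H]1O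
F8 | step 1 | (2R,3E)-4-[dimethyl(phenyl)silyl]but-3-en-2-ol | C[C@@H](O)/C=C/[Si](C)(C)c1ccccc1
F9 | step 1 | {(1E,3R)-3-[(1-ethoxyethenyl)oxy]but-1-en-1-yl}dimethyl(phenyl)silane | C=C(OCC)O[C@H](C)/C=C/[Si](C)(C)c1ccccc1
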